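**65.6% of the E charged stands as X on the plateau of the eta run, and that mean, a reading with its scatter, gives b = 1.20: the rate at which the step to Z uses E over the rate at which the step to G uses it, both at the start.** The field calls such a ratio a selectivity factor.

- eta: E 0.50 M; the very flask that is asked about, followed so far
- flask: E 0.50 M; time 2.5 d

- eta (time / h: X / %, E / %): 2.50: 51.2, 1.5; 8.00: 65.6, 0; 15.0: 65.4, 0; 20.0: 66.2, 0; 30.0: 65.3, 0

(readings scatter by 0.5 percentage points)

- percentages count the E that a species holds: one Z counts as two
- steps under discussion: E -> G; 2 E -> Z; G -> X
- the reaction counts as stopped when no species that holds the E changes by six tenths of a point or more over the second half of the time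

* the state of affairs at 2.5 d: stopped, and by what, or still going (forward and back rates have come level / it is still moving / all of E has reacted)
* how much X there is at 2.5 d, in percent of the E charged

The step to G has a fixed time constant. The step to Z goes with the square of E, so its time constant lengthens as E falls, and the ratio falls in step with E. Summed over the whole consumption of E, the share passing through G is the natural logarithm of one plus b, divided by b. G has one listed exit, X, so that share is the final X, and by this reckoning Z, which was not read in the eta run, holds the remaining 34.4%.

The asked flask and the eta run look alike because they are the same flask: the same charge of 0.50 M, hence the same b. The asked time of 60 h is twice that of the last reading. E reads 0% from 8.00 h on, and 60 h lies later, so my reckoning for the flask is the plateau, 65.6%.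

The forecast says all of E has reacted, with X at 65.6%, between 64.9% and 66.4%; in its words: “The flask should therefore simply stay put”.

The flask ends with this state: all of E has reacted, E standing at 0%, X at 65.9%, below the forecast's high end, and Z at 34.1%.

    E → G (k = 0.0210 min⁻¹)
    2 E → Z (k = 0.0250 M⁻¹ min⁻¹)
    G → X (k = 0.0150 min⁻¹)

The neighbouring flask differs by its charge, 0.12 M of E against 0.50 M. Taken in proportion to the charge, the value 1.20 becomes 0.289 in the neighbouring flask, which is less, and the same law gives 87.8% of X. The neighbouring flask itself stands at 2.50 d with E at 0%, Z at 12.0% and X at 88.0%.

The numbers in the tables were generated by integration with made-up constants, noise included.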